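Late in the delta run the left-handed substrate stopped falling, at 7% and then 5%, and I read that as the end of what its 0.073 M of solid reagent, the limiting reagent there, could pay for. The flask differs from delta in one setting: it has twice that solid.

the same everywhere: left-handed substrate 0.073 M; right-handed substrate 0.073 M

|  | solid reagent | free catalyst | remark | time |
|---|---|---|---|---|
| theta | 0.146 M | 0.50 mM | run made earlier |  |
| gamma | 0.146 M | 0.79 mM | run made earlier |  |
| delta | 0.073 M | 0.36 mM | run made earlier |  |
| flask | 0.146 M | 0.36 mM |  | 6.0 d |

| run | time / d | right-handed substrate / % | left-handed substrate / % | left-handed product / % |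
|---|---|---|---|---|
| theta | 0.417 | 50 | 42 | 5 |
| theta | 1.25 | 49 | 21 | 15 |
| theta | 2.00 | 44 | 8 | 23 |
| theta | 3.00 | 43 | 2 | 29 |
| theta | 5.00 | 31 | 0 | 31 |
| gamma | 0.417 | 50 | 38 | 5 |
| gamma | 0.833 | 49 | 27 | 10 |
| gamma | 1.25 | 48 | 23 | 14 |
| gamma | 2.50 | 43 | 0 | 27 |
| gamma | 5.00 | 22 | 1 | 38 |
| delta | 0.417 | 46 | 44 | 2 |
| delta | 1.25 | 48 | 26 | 14 |
| delta | 2.00 | 50 | 13 | 23 |
| delta | 3.00 | 47 | 7 | 22 |
| delta | 5.00 | 51 | 5 | 25 |

(scatter of a reading: 2 percentage points)

- whether the excess of right-handed substrate over left-handed substrate among what is left of the two reaches 80% by 6.0 d (no / yes)
- the highest excess of right-handed substrate over left-handed substrate among what is left of the two up to 6.0 d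

- free catalyst is single-handed; left-handed substrate and right-handed substrate are mirror images of each other, charged as a racemate, each of them at the stated concentration
- solid reagent is a solid; its amount is given per volume of the solution
- the analysis behind the earlier runs scatters by 2 percentage points, standard deviation
- what may be going on: free catalyst + left-handed substrate <-> catalyst intermediate A; free catalyst + right-handed substrate <-> catalyst intermediate B; partner + catalyst intermediate A -> free catalyst + left-handed product; partner + catalyst intermediate B -> free catalyst + right-handed product; left-handed product <-> right-handed product; solid reagent <-> partner; 2 partner -> self-condensation product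
- at the start none of the solid reagent is in solution

Before that stop the fall in delta looked like a straight line, not a curve, so I watched what the solid puts into solution, the partner, and not the substrate. I called the feed rate the share of both substrates charged that left-handed substrate loses per day on the straight stretch, 0.196 d⁻¹ in delta.

The excess reaches 80% when left-handed substrate stands at 5.22% beside right-handed substrate near 47%. For the flask, which has delta's catalyst, I started from delta's 44% at 0.417 d: the feed rate put the wanted level at 2.40 d and the end of left-handed substrate at 2.66 d, earlier than 6.0 d. By my reckoning the flask needed 47.8% of the substrates to react, less than the 88.0% I got by doubling what delta had used up at its last reading.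

The weak link was a slope read with half the flask's solid. The theta run, with the flask's solid but more catalyst than the flask, gave 0.215 d⁻¹, which moves my date to 2.22 d. I committed to yes, with a top near 100%.

The forecast, on other grounds than mine, said yes, with a top of 96%, holding that “the rate scales roughly with catalyst”.

The flask gave yes, with a top of 100%.

    free catalyst + left-handed substrate ⇌ catalyst intermediate A (K = 140 M⁻¹, k = 20.0 M⁻¹ s⁻¹)
    free catalyst + right-handed substrate ⇌ catalyst intermediate B (K = 6.00 M⁻¹, k = 0.850 M⁻¹ s⁻¹)
    partner + catalyst intermediate A → free catalyst + left-handed product (k = 0.220 M⁻¹ s⁻¹)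
    partner + catalyst intermediate B → free catalyst + right-handed product (k = 0.0880 M⁻¹ s⁻¹)
    left-handed product ⇌ right-handed product (k = 7.20 × 10⁻⁵ s⁻¹)
    solid reagent ⇌ partner, rate k6*(cs6 - [partner]) while solid is left; crystals form when [partner] > cs6 (solubility = 24.0 mM, k = 2.20 × 10⁻⁵ s⁻¹)
    2 partner → self-condensation product (k = 7.50 × 10⁻⁴ M⁻¹ s⁻¹)

In the flask the excess reached 80% at 2.38 d, when right-handed substrate stood at 48.1% of the two substrates charged together. In the gamma run, with twice delta's catalyst and twice its solid, delta's feed rate put the end of left-handed substrate at 2.36 d, and gamma read 0% at 2.50 d.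

The readings come from a simulation from invented constants; scatter was added.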